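Labels: benzofuran numbering (O1, C2, C3, C3a, C4 to C7, C7a). Ring A is the aryl group on C2, ring B the fused arene, ring C the aryl group on Cβ of the C5 side chain Cα(OH)–Cβ(CH2OH).
Feature: ring A on C2 and CH2OH on C3 stand trans on the dihydrofuran ring. This is the syn array of an open-chain 1,2-diarylpropane-1,3-diol whose carbinol oxygen is O1, provided the ring is closed at O1–C7a and C2–O1 is never broken. Cα/Cβ repeat this array in the same absolute sense (C2 S, C3 R, Cα S, Cβ R).
Disconnections: Cα–Cβ (Evans syn-aldol of the ring C arylacetyl imide on the C5 aldehyde), then O1–C7a (intramolecular copper-catalysed O-arylation of an ortho-bromoarene), then C2–C3 (Evans syn-aldol of the ring B arylacetyl imide on O-benzylvanillin, same (S)-auxiliary).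
Ring order: rings A, B and C are bought as arenes. The dihydrofuran ring is the only ring made, after its two stereocentres are in place and before the side chain is built.
Ring B enters as a 2-bromoarylacetic acid made from 4-amino-3-methoxybenzoic acid, with NH2 exchanged for Br before the acetate carbons are attached.

Key step: step 10

Remark: BrZnCH2CO2Et is taken as the commercial THF solution (otherwise it is made from ethyl bromoacetate and zinc dust).

Step 1
Reactants: 1 4-amino-3-methoxybenzoic acid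
Product: 2 4-amino-3-iodo-5-methoxybenzoic acid
Conditions: NIS (1.05 equiv), DMF, 0 °C to rt, dark
Reagents that add atoms: N-iodosuccinimide, O=C1CCC(=O)N1I
Why: Electrophilic aromatic iodination (SEAr): NH2 is the strongest donor on the ring and its para position and one ortho position are occupied, so iodine should enter only at the free ortho carbon, the future C3a.

Step 2
Reactants: 2 4-amino-3-iodo-5-methoxybenzoic acid
Product: 4 4-bromo-3-iodo-5-methoxybenzoic acid, via diazonium bromide 3 (not isolated)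
Conditions: NaNO2 (1.1 equiv), 48% aq HBr, MeCN/H2O, 0 °C; then CuBr (0.3 equiv), 48% aq HBr, 0 to 60 °C
Reagents that add atoms: hydrogen bromide, Br; sodium nitrite, [Na+].[O-]N=O (its nitrogen is found in 3 only)
Why: Sandmeyer bromination: diazotisation and electron transfer from CuBr give the aryl radical that takes up bromine at the future C7a, and doing this before any acetate carbon is attached avoids a 2-aminophenylacetate, which would lactamise to an oxindole.

Step 3
Reactants: 4 4-bromo-3-iodo-5-methoxybenzoic acid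
Product: 5 tert-butyl 4-bromo-3-iodo-5-methoxybenzoate
Conditions: tBuOC(=NH)CCl3 (2 equiv), THF, rt
Reagents that add atoms: tert-butyl 2,2,2-trichloroacetimidate, CC(C)(C)OC(=N)C(Cl)(Cl)Cl
Why: Alkylative esterification with a trichloroacetimidate: the acid protonates the imidate and the carboxylate captures the tert-butyl cation, giving an ester bulky enough to outlast LiOH, LiBH4 and hot Cs2CO3 later on.

Step 4
Reactants: 5 tert-butyl 4-bromo-3-iodo-5-methoxybenzoate
Product: 6 tert-butyl 4-bromo-3-(2-ethoxy-2-oxoethyl)-5-methoxybenzoate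
Conditions: BrZnCH2CO2Et (1.2 equiv, 0.5 M in THF), Pd(PPh3)4 (5 mol %), THF, 55 °C
Reagents that add atoms: (2-ethoxy-2-oxoethyl)zinc bromide, CCOC(=O)C[Zn]Br
Why: Negishi-type cross-coupling of a Reformatsky reagent: triphenylphosphine-bound zerovalent palladium inserts into the weaker C–I bond much faster than into the C–Br bond, which after coupling is flanked on both sides, so a slight excess of the zinc enolate should give the monoarylacetate with bromine intact.

Step 5
Reactants: 6 tert-butyl 4-bromo-3-(2-ethoxy-2-oxoethyl)-5-methoxybenzoate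
Product: 8 [2-bromo-5-(tert-butoxycarbonyl)-3-methoxyphenyl]acetic acid, via lithium carboxylate 7 (not isolated)
Conditions: LiOH·H2O (1.5 equiv), THF/H2O, 0 °C to rt; then 1 M HCl to pH 3, 0 °C
Reagents that add atoms: lithium hydroxide, [Li+].[OH-]
Why: Chemoselective saponification (acyl–oxygen cleavage): hydroxide attacks the unhindered ethyl ester while the tert-butyl benzoate is shielded, and brief cold acidification does not cleave it.

Step 6
Reactants: 8 [2-bromo-5-(tert-butoxycarbonyl)-3-methoxyphenyl]acetic acid, 9 (S)-4-benzyl-2-oxazolidinone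
Product: 11 tert-butyl 3-{2-[(4S)-4-benzyl-2-oxo-1,3-oxazolidin-3-yl]-2-oxoethyl}-4-bromo-5-methoxybenzoate, via mixed pivalic anhydride 10 (not isolated)
Conditions: PivCl (1.05 equiv), Et3N (2.5 equiv), THF, −20 °C; then LiCl (1.1 equiv), 9 (1.0 equiv), −20 °C to rt
Reagents that add atoms: pivaloyl chloride, CC(C)(C)C(=O)Cl (its atoms are found in 10 only)
Why: N-Acylation of the Evans auxiliary through a mixed anhydride: LiCl/Et3N makes the oxazolidinone nucleophilic enough without a strong base, attack goes to the less hindered arylacetyl carbonyl, and the aryl bromide and the acidic benzylic CH2 are left alone.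

Step 7
Reactants: 11 tert-butyl 3-{2-[(4S)-4-benzyl-2-oxo-1,3-oxazolidin-3-yl]-2-oxoethyl}-4-bromo-5-methoxybenzoate, 12 4-benzyloxy-3-methoxybenzaldehyde
Product: 15 tert-butyl 3-[(2S,3S)-1-[(4S)-4-benzyl-2-oxo-1,3-oxazolidin-3-yl]-3-(4-benzyloxy-3-methoxyphenyl)-3-hydroxy-1-oxopropan-2-yl]-4-bromo-5-methoxybenzoate, via Z-boron enolate 13 (not isolated), via boron aldolate 14 (not isolated)
Conditions: Bu2BOTf (1.15 equiv), iPr2NEt (1.3 equiv), CH2Cl2, −78 to 0 °C; 12 (1.2 equiv), −78 to −10 °C; then pH 7 phosphate buffer, MeOH, 30% H2O2, 0 °C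
Reagents that add atoms: dibutylboron triflate, CCCCB(CCCC)OS(=O)(=O)C(F)(F)F (its boron unit is found in 13 and 14 only)
Why: Evans boron syn-aldol: soft enolisation gives the Z-enolate, which adds through a closed Zimmerman–Traxler chair on the face left open by the benzyl group of the (S)-auxiliary, so the future C3 (2S in the adduct) and the future C2 (3S) are set together as the syn pair.

Step 8
Reactants: 15 tert-butyl 3-[(2S,3S)-1-[(4S)-4-benzyl-2-oxo-1,3-oxazolidin-3-yl]-3-(4-benzyloxy-3-methoxyphenyl)-3-hydroxy-1-oxopropan-2-yl]-4-bromo-5-methoxybenzoate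
Product: 16 tert-butyl 3-[(1S,2R)-1-(4-benzyloxy-3-methoxyphenyl)-1,3-dihydroxypropan-2-yl]-4-bromo-5-methoxybenzoate
Conditions: LiBH4 (2.5 equiv), MeOH (2.5 equiv), THF, 0 °C; then sat aq NH4Cl
Reagents that add atoms: none
Why: Reductive cleavage of an N-acyl oxazolidinone with LiBH4/MeOH: hydride goes to the exocyclic imide carbonyl, helped by the neighbouring alkoxide, while the tert-butyl ester, the aryl bromide and both stereocentres stay untouched at 0 °C (the descriptor of the aryl-bearing carbon changes from S to R through the priority rules only).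

Step 9
Reactants: 16 tert-butyl 3-[(1S,2R)-1-(4-benzyloxy-3-methoxyphenyl)-1,3-dihydroxypropan-2-yl]-4-bromo-5-methoxybenzoate
Product: 17 tert-butyl 3-[(1S,2R)-1-(4-benzyloxy-3-methoxyphenyl)-1-hydroxy-3-(triisopropylsilyloxy)propan-2-yl]-4-bromo-5-methoxybenzoate
Conditions: TIPSCl (1.1 equiv), imidazole (2.5 equiv), CH2Cl2, 0 °C to rt
Reagents that add atoms: triisopropylsilyl chloride, CC(C)[Si](Cl)(C(C)C)C(C)C
Why: Sterically controlled silylation: TIPSCl should react at the primary hydroxyl only, and TIPS is chosen over a smaller silyl group because either hydroxyl of 16 could close a five-membered ring onto C7a, so a base-induced 1,3 oxygen-to-oxygen silyl shift must not occur in step 10.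

Step 10
Reactants: 17 tert-butyl 3-[(1S,2R)-1-(4-benzyloxy-3-methoxyphenyl)-1-hydroxy-3-(triisopropylsilyloxy)propan-2-yl]-4-bromo-5-methoxybenzoate
Product: 18 tert-butyl (2S,3R)-2-(4-benzyloxy-3-methoxyphenyl)-7-methoxy-3-[(triisopropylsilyloxy)methyl]-2,3-dihydro-1-benzofuran-5-carboxylate
Conditions: CuI (15 mol %), 3,4,7,8-tetramethyl-1,10-phenanthroline (30 mol %), Cs2CO3 (2 equiv), 4 Å MS, degassed toluene (0.05 M), 110 °C, Ar
Reagents that add atoms: none
Why: This is an Ullmann-type intramolecular O-arylation, the copper-catalysed C–O cross-coupling by which 2-(2-haloaryl)ethanols are known to give 2,3-dihydrobenzofurans: Cs2CO3 hands the C2 oxygen to phenanthroline-bound monovalent copper, the metal then inserts into the adjacent C7a–Br bond and reaches the trivalent state inside a six-membered chelate ring, and C–O reductive elimination sets the catalyst free and leaves the O1–C7a bond. The dihydrofuran ring therefore closes as a five-membered ring by contraction of that six-membered metallacycle, formally a 5-exo substitution by O1 at the sp2 carbon C7a with loss of bromide. No stereocentre is made here, since neither C2–O1 nor any bond at C3 is broken, so the syn (1S,2R) array that the aldol of step 7 installed reappears as the trans (2S,3R) ring. The step needs a choice between two oxygens that could each close a five-membered ring onto C7a, and the TIPS ether on the primary oxygen, too bulky to shift to the secondary alkoxide under carbonate, secures it. It also needs full retention at the easily ionised p-alkoxybenzylic C2, which the basic, aprotic medium free of Lewis acids secures, and the monoprotected diol has no carbonyl group through which a retro-aldol split could run. The ester para to bromine helps the insertion at the doubly flanked C7a, and strict exclusion of O2 keeps the copper–phenanthroline pair from dehydrogenating the benzylic alcohol.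

Step 11
Reactants: 18 tert-butyl (2S,3R)-2-(4-benzyloxy-3-methoxyphenyl)-7-methoxy-3-[(triisopropylsilyloxy)methyl]-2,3-dihydro-1-benzofuran-5-carboxylate
Product: 19 [(2S,3R)-2-(4-benzyloxy-3-methoxyphenyl)-7-methoxy-3-[(triisopropylsilyloxy)methyl]-2,3-dihydro-1-benzofuran-5-yl]methanol
Conditions: LiAlH4 (1.5 equiv), THF, 0 °C to rt; aq work-up
Reagents that add atoms: none
Why: Ester reduction with LiAlH4: the tert-butyl benzoate is the only reducible group left, and the benzyl ether, the TIPS ether and the cyclic aryl ether are inert to hydride.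

Step 12
Reactants: 19 [(2S,3R)-2-(4-benzyloxy-3-methoxyphenyl)-7-methoxy-3-[(triisopropylsilyloxy)methyl]-2,3-dihydro-1-benzofuran-5-yl]methanol
Product: 20 (2S,3R)-2-(4-benzyloxy-3-methoxyphenyl)-7-methoxy-3-[(triisopropylsilyloxy)methyl]-2,3-dihydro-1-benzofuran-5-carbaldehyde
Conditions: activated MnO2 (15 equiv), CH2Cl2, rt
Reagents that add atoms: none
Why: Benzylic alcohol oxidation with MnO2: the electron-rich primary benzylic alcohol is the only free hydroxyl, the oxidation stops at the aldehyde, and the neutral heterogeneous medium does not disturb C2 or C3.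

Step 13
Reactants: 21 (4-benzyloxy-3-methoxyphenyl)acetic acid, 9 (S)-4-benzyl-2-oxazolidinone
Product: 23 (4S)-4-benzyl-3-[(4-benzyloxy-3-methoxyphenyl)acetyl]-1,3-oxazolidin-2-one, via mixed pivalic anhydride 22 (not isolated)
Conditions: PivCl (1.05 equiv), Et3N (2.5 equiv), THF, −20 °C; then LiCl (1.1 equiv), 9 (1.0 equiv), −20 °C to rt
Reagents that add atoms: pivaloyl chloride, CC(C)(C)C(=O)Cl (its atoms are found in 22 only)
Why: N-Acylation of the Evans auxiliary through a mixed anhydride, the same operation as in step 6 on a less hindered arylacetic acid.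

Step 14
Reactants: 23 (4S)-4-benzyl-3-[(4-benzyloxy-3-methoxyphenyl)acetyl]-1,3-oxazolidin-2-one, 20 (2S,3R)-2-(4-benzyloxy-3-methoxyphenyl)-7-methoxy-3-[(triisopropylsilyloxy)methyl]-2,3-dihydro-1-benzofuran-5-carbaldehyde
Product: 26 (4S)-4-benzyl-3-[(2S,3S)-2-(4-benzyloxy-3-methoxyphenyl)-3-{(2S,3R)-2-(4-benzyloxy-3-methoxyphenyl)-7-methoxy-3-[(triisopropylsilyloxy)methyl]-2,3-dihydro-1-benzofuran-5-yl}-3-hydroxypropanoyl]-1,3-oxazolidin-2-one, via Z-boron enolate 24 (not isolated), via boron aldolate 25 (not isolated)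
Conditions: 23 (1.4 equiv), Bu2BOTf (1.5 equiv), iPr2NEt (1.8 equiv), CH2Cl2, −78 to 0 °C; 20 (1.0 equiv), −78 to −10 °C; then pH 7 phosphate buffer, MeOH, 30% H2O2, 0 °C
Reagents that add atoms: dibutylboron triflate, CCCCB(CCCC)OS(=O)(=O)C(F)(F)F (its boron unit is found in 24 and 25 only)
Why: Second Evans boron syn-aldol: the Z-enolate adds through the Zimmerman–Traxler chair on the face left open by the (S)-auxiliary, which sets Cβ (2S in the adduct) and Cα (3S) together as the syn pair under reagent control, the distant C2 and C3 having no say, while the excess of amine keeps free boron triflate away from the C2–O1 bond.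

Step 15
Reactants: 26 (4S)-4-benzyl-3-[(2S,3S)-2-(4-benzyloxy-3-methoxyphenyl)-3-{(2S,3R)-2-(4-benzyloxy-3-methoxyphenyl)-7-methoxy-3-[(triisopropylsilyloxy)methyl]-2,3-dihydro-1-benzofuran-5-yl}-3-hydroxypropanoyl]-1,3-oxazolidin-2-one
Product: 27 (1S,2R)-2-(4-benzyloxy-3-methoxyphenyl)-1-{(2S,3R)-2-(4-benzyloxy-3-methoxyphenyl)-7-methoxy-3-[(triisopropylsilyloxy)methyl]-2,3-dihydro-1-benzofuran-5-yl}propane-1,3-diol
Conditions: LiBH4 (2.5 equiv), MeOH (2.5 equiv), THF, 0 °C; then sat aq NH4Cl
Reagents that add atoms: none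
Why: Reductive cleavage of the N-acyl oxazolidinone with LiBH4/MeOH as in step 8, which turns the imide carbonyl into the CH2OH group on Cβ without touching any stereocentre (Cβ becomes R through the priority rules only).

Step 16
Reactants: 27 (1S,2R)-2-(4-benzyloxy-3-methoxyphenyl)-1-{(2S,3R)-2-(4-benzyloxy-3-methoxyphenyl)-7-methoxy-3-[(triisopropylsilyloxy)methyl]-2,3-dihydro-1-benzofuran-5-yl}propane-1,3-diol
Product: 28 (1S,2R)-2-(4-benzyloxy-3-methoxyphenyl)-1-[(2S,3R)-2-(4-benzyloxy-3-methoxyphenyl)-3-(hydroxymethyl)-7-methoxy-2,3-dihydro-1-benzofuran-5-yl]propane-1,3-diol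
Conditions: Bu4NF (1.5 equiv), THF, 0 °C to rt
Reagents that add atoms: none
Why: Fluoride-induced desilylation driven by the strong Si–F bond, placed before the hydrogenolysis so that basic fluoride never meets a free ring A phenol, whose phenoxide could open the C2–O1 bond through a quinone methide.

Step 17
Reactants: 28 (1S,2R)-2-(4-benzyloxy-3-methoxyphenyl)-1-[(2S,3R)-2-(4-benzyloxy-3-methoxyphenyl)-3-(hydroxymethyl)-7-methoxy-2,3-dihydro-1-benzofuran-5-yl]propane-1,3-diol
Product: 29 (1S,2R)-1-[(2S,3R)-2-(4-hydroxy-3-methoxyphenyl)-3-(hydroxymethyl)-7-methoxy-2,3-dihydro-1-benzofuran-5-yl]-2-(4-hydroxy-3-methoxyphenyl)propane-1,3-diol (target)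
Conditions: H2 (1 atm), 10% Pd/C, EtOAc/EtOH 1:1, rt, stopped at full conversion
Reagents that add atoms: none
Why: Catalytic hydrogenolysis: aryl benzyl ethers are cleaved on Pd/C in a neutral solvent well before the secondary benzylic alcohol at Cα and the cyclic benzylic ether C2–O1, so the reaction is stopped as soon as both O-benzyl groups are gone and no stereocentre is touched.

Compound list
1 | 4-amino-3-methoxybenzoic acid | Nc1ccc(C(=O)O)cc1OC | starting material
2 | 4-amino-3-iodo-5-methoxybenzoic acid | Nc1c(I)cc(C(=O)O)cc1OC | intermediate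
3 | 4-carboxy-2-iodo-6-methoxybenzenediazonium bromide (not isolated) | COc1cc(C(=O)O)cc(I)c1[N+]#N.[Br-] | intermediate
4 | 4-bromo-3-iodo-5-methoxybenzoic acid | COc1cc(C(=O)O)cc(I)c1Br | intermediate
5 | tert-butyl 4-bromo-3-iodo-5-methoxybenzoate | COc1cc(C(=O)OC(C)(C)C)cc(I)c1Br | intermediate
6 | tert-butyl 4-bromo-3-(2-ethoxy-2-oxoethyl)-5-methoxybenzoate | CCOC(=O)Cc1cc(C(=O)OC(C)(C)C)cc(OC)c1Br | intermediate
7 | lithium [2-bromo-5-(tert-butoxycarbonyl)-3-methoxyphenyl]acetate (not isolated) | [Li+].[O-]C(=O)Cc1cc(C(=O)OC(C)(C)C)cc(OC)c1Br | intermediate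
8 | [2-bromo-5-(tert-butoxycarbonyl)-3-methoxyphenyl]acetic acid | OC(=O)Cc1cc(C(=O)OC(C)(C)C)cc(OC)c1Br | intermediate
9 | (S)-4-benzyl-2-oxazolidinone | O=C1OC[C@H](Cc2ccccc2)N1 | starting material
10 | mixed anhydride of 8 and pivalic acid (not isolated) | CC(C)(C)C(=O)OC(=O)Cc1cc(C(=O)OC(C)(C)C)cc(OC)c1Br | intermediate
11 | tert-butyl 3-{2-[(4S)-4-benzyl-2-oxo-1,3-oxazolidin-3-yl]-2-oxoethyl}-4-bromo-5-methoxybenzoate | O=C(Cc1cc(C(=O)OC(C)(C)C)cc(OC)c1Br)N1C(=O)OC[C@@H]1Cc1ccccc1 | intermediate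
12 | 4-benzyloxy-3-methoxybenzaldehyde | COc1cc(C=O)ccc1OCc1ccccc1 | starting material
13 | Z-dibutylboron enolate of 11 (not isolated) | CCCCB(CCCC)O/C(=C\c1cc(C(=O)OC(C)(C)C)cc(OC)c1Br)N1C(=O)OC[C@@H]1Cc1ccccc1 | intermediate
14 | O-dibutylboryl derivative (boron aldolate) of 15 (not isolated) | COc1cc([C@@H](OB(CCCC)CCCC)[C@@H](C(=O)N2C(=O)OC[C@@H]2Cc2ccccc2)c2cc(C(=O)OC(C)(C)C)cc(OC)c2Br)ccc1OCc1ccccc1 | intermediate
15 | tert-butyl 3-[(2S,3S)-1-[(4S)-4-benzyl-2-oxo-1,3-oxazolidin-3-yl]-3-(4-benzyloxy-3-methoxyphenyl)-3-hydroxy-1-oxopropan-2-yl]-4-bromo-5-methoxybenzoate (syn aldol adduct) | COc1cc([C@@H](O)[C@@H](C(=O)N2C(=O)OC[C@@H]2Cc2ccccc2)c2cc(C(=O)OC(C)(C)C)cc(OC)c2Br)ccc1OCc1ccccc1 | intermediate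
16 | tert-butyl 3-[(1S,2R)-1-(4-benzyloxy-3-methoxyphenyl)-1,3-dihydroxypropan-2-yl]-4-bromo-5-methoxybenzoate | COc1cc([C@@H](O)[C@@H](CO)c2cc(C(=O)OC(C)(C)C)cc(OC)c2Br)ccc1OCc1ccccc1 | intermediate
17 | tert-butyl 3-[(1S,2R)-1-(4-benzyloxy-3-methoxyphenyl)-1-hydroxy-3-(triisopropylsilyloxy)propan-2-yl]-4-bromo-5-methoxybenzoate (key-step precursor) | COc1cc([C@@H](O)[C@@H](CO[Si](C(C)C)(C(C)C)C(C)C)c2cc(C(=O)OC(C)(C)C)cc(OC)c2Br)ccc1OCc1ccccc1 | intermediate
18 | tert-butyl (2S,3R)-2-(4-benzyloxy-3-methoxyphenyl)-7-methoxy-3-[(triisopropylsilyloxy)methyl]-2,3-dihydro-1-benzofuran-5-carboxylate (key-step product) | COc1cc([C@H]2Oc3c(OC)cc(C(=O)OC(C)(C)C)cc3[C@@H]2CO[Si](C(C)C)(C(C)C)C(C)C)ccc1OCc1ccccc1 | intermediate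
19 | [(2S,3R)-2-(4-benzyloxy-3-methoxyphenyl)-7-methoxy-3-[(triisopropylsilyloxy)methyl]-2,3-dihydro-1-benzofuran-5-yl]methanol | COc1cc([C@H]2Oc3c(OC)cc(CO)cc3[C@@H]2CO[Si](C(C)C)(C(C)C)C(C)C)ccc1OCc1ccccc1 | intermediate
20 | (2S,3R)-2-(4-benzyloxy-3-methoxyphenyl)-7-methoxy-3-[(triisopropylsilyloxy)methyl]-2,3-dihydro-1-benzofuran-5-carbaldehyde | COc1cc([C@H]2Oc3c(OC)cc(C=O)cc3[C@@H]2CO[Si](C(C)C)(C(C)C)C(C)C)ccc1OCc1ccccc1 | intermediate
21 | (4-benzyloxy-3-methoxyphenyl)acetic acid | COc1cc(CC(=O)O)ccc1OCc1ccccc1 | starting material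
22 | mixed anhydride of 21 and pivalic acid (not isolated) | COc1cc(CC(=O)OC(=O)C(C)(C)C)ccc1OCc1ccccc1 | intermediate
23 | (4S)-4-benzyl-3-[(4-benzyloxy-3-methoxyphenyl)acetyl]-1,3-oxazolidin-2-one | COc1cc(CC(=O)N2C(=O)OC[C@@H]2Cc2ccccc2)ccc1OCc1ccccc1 | intermediate
24 | Z-dibutylboron enolate of 23 (not isolated) | CCCCB(CCCC)O/C(=C\c1ccc(OCc2ccccc2)c(OC)c1)N1C(=O)OC[C@@H]1Cc1ccccc1 | intermediate
25 | O-dibutylboryl derivative (boron aldolate) of 26 (not isolated) | COc1cc([C@H]2Oc3c(OC)cc([C@@H](OB(CCCC)CCCC)[C@@H](C(=O)N4C(=O)OC[C@@H]4Cc4ccccc4)c4ccc(OCc5ccccc5)c(OC)c4)cc3[C@@H]2CO[Si](C(C)C)(C(C)C)C(C)C)ccc1OCc1ccccc1 | intermediate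
26 | (4S)-4-benzyl-3-[(2S,3S)-2-(4-benzyloxy-3-methoxyphenyl)-3-{(2S,3R)-2-(4-benzyloxy-3-methoxyphenyl)-7-methoxy-3-[(triisopropylsilyloxy)methyl]-2,3-dihydro-1-benzofuran-5-yl}-3-hydroxypropanoyl]-1,3-oxazolidin-2-one | COc1cc([C@H]2Oc3c(OC)cc([C@@H](O)[C@@H](C(=O)N4C(=O)OC[C@@H]4Cc4ccccc4)c4ccc(OCc5ccccc5)c(OC)c4)cc3[C@@H]2CO[Si](C(C)C)(C(C)C)C(C)C)ccc1OCc1ccccc1 | intermediate
27 | (1S,2R)-2-(4-benzyloxy-3-methoxyphenyl)-1-{(2S,3R)-2-(4-benzyloxy-3-methoxyphenyl)-7-methoxy-3-[(triisopropylsilyloxy)methyl]-2,3-dihydro-1-benzofuran-5-yl}propane-1,3-diol | COc1cc([C@H]2Oc3c(OC)cc([C@@H](O)[C@@H](CO)c4ccc(OCc5ccccc5)c(OC)c4)cc3[C@@H]2CO[Si](C(C)C)(C(C)C)C(C)C)ccc1OCc1ccccc1 | intermediate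
28 | (1S,2R)-2-(4-benzyloxy-3-methoxyphenyl)-1-[(2S,3R)-2-(4-benzyloxy-3-methoxyphenyl)-3-(hydroxymethyl)-7-methoxy-2,3-dihydro-1-benzofuran-5-yl]propane-1,3-diol | COc1cc([C@H]2Oc3c(OC)cc([C@@H](O)[C@@H](CO)c4ccc(OCc5ccccc5)c(OC)c4)cc3[C@@H]2CO)ccc1OCc1ccccc1 | intermediate
29 | (1S,2R)-1-[(2S,3R)-2-(4-hydroxy-3-methoxyphenyl)-3-(hydroxymethyl)-7-methoxy-2,3-dihydro-1-benzofuran-5-yl]-2-(4-hydroxy-3-methoxyphenyl)propane-1,3-diol (CNP0294468.1) | COc1cc([C@H]2Oc3c(OC)cc([C@@H](O)[C@@H](CO)c4ccc(O)c(OC)c4)cc3[C@@H]2CO)ccc1O | target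

Total step count: 17. Longest linear sequence: 16 (steps 1 to 12 and 14 to 17, from 1). Step 13 is the one-step side branch.

Steps most likely to fail

Step 10 (key step). Insertion of copper into the C7a–Br bond, which is flanked by OMe and by the branched side chain, may be slow. Hydrodebromination and copper-mediated dehydrogenation of the benzylic alcohol could then take over during the long heating. The fallback first puts O1 on ring B and then closes the ring at C2. Setting out from 17, Miyaura borylation (B2pin2, Pd(OAc)2, SPhos, KOAc, dioxane, 90 °C) should give the pinacol boronate F1. Oxidation (30% H2O2, THF/pH 7 buffer, 0 °C) should then give the ortho-hydroxyaryl diol monoether F2. A catalytic amount of camphorsulfonic acid in CH2Cl2 at 0 °C ionises the p-benzyloxybenzylic alcohol, and the phenol oxygen captures the cation anti to the CH2OTIPS group on C3. The trans ring is also the thermodynamic product, so the route is rejoined at 18. In this variant C2 is re-formed under the control of C3 instead of being carried through.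

Step 7. Addition of the crowded ortho-bromoaryl enolate to an electron-rich aldehyde may be slow. Warming may bring reversal of the boron aldolate and epimerisation at the doubly activated α-carbon, that is, poor diastereoselectivity. The fallback uses another auxiliary class, another metal and a milder cleavage. Setting out from 8, coupling with commercial (S)-4-benzyl-1,3-thiazolidine-2-thione (EDC·HCl, DMAP, CH2Cl2) should give the N-arylacetyl thiazolidinethione F3. Its chlorotitanium enolate (TiCl4, iPr2NEt, N-methyl-2-pyrrolidinone, CH2Cl2, 0 °C) adds to 12 at −78 °C through the non-chelated chair to the thiazolidinethione syn adduct F4, which has the same (2S,3S) configuration. NaBH4 in THF/EtOH at 0 °C then displaces the thione auxiliary and reduces the acyl group. This rejoins the route at 16 and skips 11 and 15.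

Step 17. Over-reduction may occur, that is, hydrogenolysis of the benzylic Cα–OH bond or of the benzylic C2–O1 bond alongside the two O-benzyl groups. The fallback runs the hydrogenolysis on a fully silylated substrate and uses fluoride last. Setting out from 27, TBSOTf and 2,6-lutidine in CH2Cl2 (−78 to 0 °C) should cap both side-chain hydroxyls to give the tris-silyl ether F5. In F5, Cα carries a bulky silyloxy group that does not ionise, and C2 is screened by the neighbouring CH2OTIPS. Hydrogenolysis (H2, 10% Pd/C, EtOAc) then gives the bisphenol F6. Bu4NF buffered with AcOH in THF removes all three silyl groups and reaches 29 directly, bypassing 28.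

Further compounds
F1 | step 10 | tert-butyl 3-[(1S,2R)-1-(4-benzyloxy-3-methoxyphenyl)-1-hydroxy-3-(triisopropylsilyloxy)propan-2-yl]-5-methoxy-4-(4,4,5,5-tetramethyl-1,3,2-dioxaborolan-2-yl)benzoate | COc1cc([C@@H](O)[C@@H](CO[Si](C(C)C)(C(C)C)C(C)C)c2cc(C(=O)OC(C)(C)C)cc(OC)c2B3OC(C)(C)C(C)(C)O3)ccc1OCc1ccccc1
F2 | step 10 | tert-butyl 3-[(1S,2R)-1-(4-benzyloxy-3-methoxyphenyl)-1-hydroxy-3-(triisopropylsilyloxy)propan-2-yl]-4-hydroxy-5-methoxybenzoate | COc1cc([C@@H](O)[C@@H](CO[Si](C(C)C)(C(C)C)C(C)C)c2cc(C(=O)OC(C)(C)C)cc(OC)c2O)ccc1OCc1ccccc1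
F3 | step 7 | tert-butyl 3-{2-[(4S)-4-benzyl-2-thioxo-1,3-thiazolidin-3-yl]-2-oxoethyl}-4-bromo-5-methoxybenzoate | O=C(Cc1cc(C(=O)OC(C)(C)C)cc(OC)c1Br)N1C(=S)SC[C@@H]1Cc1ccccc1
F4 | step 7 | tert-butyl 3-[(2S,3S)-1-[(4S)-4-benzyl-2-thioxo-1,3-thiazolidin-3-yl]-3-(4-benzyloxy-3-methoxyphenyl)-3-hydroxy-1-oxopropan-2-yl]-4-bromo-5-methoxybenzoate | COc1cc([C@@H](O)[C@@H](C(=O)N2C(=S)SC[C@@H]2Cc2ccccc2)c2cc(C(=O)OC(C)(C)C)cc(OC)c2Br)ccc1OCc1ccccc1
F5 | step 17 | 1,3-bis-O-(tert-butyldimethylsilyl) ether of 27 (Cα S, Cβ R, C2 S, C3 R) | COc1cc([C@H]2Oc3c(OC)cc([C@@H](O[Si](C)(C)C(C)(C)C)[C@@H](CO[Si](C)(C)C(C)(C)C)c4ccc(OCc5ccccc5)c(OC)c4)cc3[C@@H]2CO[Si](C(C)C)(C(C)C)C(C)C)ccc1OCc1ccccc1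
F6 | step 17 | bisphenol from F5 by loss of both O-benzyl groups (Cα S, Cβ R, C2 S, C3 R) | COc1cc([C@H]2Oc3c(OC)cc([C@@H](O[Si](C)(C)C(C)(C)C)[C@@H](CO[Si](C)(C)C(C)(C)C)c4ccc(O)c(OC)c4)cc3[C@@H]2CO[Si](C(C)C)(C(C)C)C(C)C)ccc1O
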